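The pyran ring is treated as a formate unit (C1–O2) laid across a monocyclic enynone (isochromene numbering). C8a is the only enolisable carbon of the carbocycle (C7 is quaternary, C5 chlorinated) and is vinylogous to the C6 ketone; C3 is an alkyne carbon. In one flask the dienolate is formylated at C8a and the new enol oxygen closes 6-endo onto silver-activated C3, making the C1–C8a and O2–C3 bonds. The precursor is a 3-alkynyl-2-chlorocyclohexenone carrying the whole dienyl ester chain. Its trans C7/C8 diol is relayed from the isopropenyl carbon of (S)-carvone, which is then excised to a 1,3-dione; the chain stereocentre comes from a rhodium-catalysed hydrogenation.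

Key step: step 17

Numbering: O2 is the ring oxygen, C1 the CH between O2 and C8a, C3 the ring carbon bearing the side chain; C4a, C5–C8 and C8a form the carbocycle.

Assumption: acid hydrolysis of the carvone epoxide is taken to open at the secondary carbon remote from the carbonyl with inversion; on this basis (S)-carvone leads to the (7S,8R) diol.

Step 1
Reactants: 1 (S)-(+)-carvone
Product: 2 (1S,4S,6S)-1-methyl-4-(prop-1-en-2-yl)-7-oxabicyclo[4.1.0]heptan-2-one
Conditions: H2O2 (30% aq.), NaOH (cat.), MeOH, 0 °C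
Reagents that add atoms: hydrogen peroxide, OO
Why: Weitz–Scheffer nucleophilic epoxidation of the enone, in which hydroperoxide adds anti to the isopropenyl group so that the epoxide is trans to it and both new centres (future C7 and C8) are set by the future C4a substituent.

Step 2
Reactants: 2 (1S,4S,6S)-1-methyl-4-(prop-1-en-2-yl)-7-oxabicyclo[4.1.0]heptan-2-one
Product: 3 (2S,3R,5S)-2,3-dihydroxy-2-methyl-5-(prop-1-en-2-yl)cyclohexan-1-one
Conditions: HClO4 (5% aq.), THF, 0 °C → rt
Reagents that add atoms: water, O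
Why: acid-catalysed epoxide hydrolysis, water attacking the secondary carbon remote from the carbonyl with inversion while the tertiary C–O bond is kept, which should give the trans diol (a regioisomeric opening would give a separable diastereomer).

Step 3
Reactants: 3 (2S,3R,5S)-2,3-dihydroxy-2-methyl-5-(prop-1-en-2-yl)cyclohexan-1-one
Product: 4 (2S,3R,5S)-2-methyl-5-(prop-1-en-2-yl)-2,3-bis(triethylsilyloxy)cyclohexan-1-one
Conditions: Et3SiOTf (2.5 equiv), 2,6-lutidine, CH2Cl2, −78 → 0 °C
Reagents that add atoms: triethylsilyl trifluoromethanesulfonate, CC[Si](CC)(CC)OS(=O)(=O)C(F)(F)F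
Why: silyl triflate silylation of the secondary and the hindered tertiary hydroxyl, which blocks retro-aldol and ketol shifts in the later basic steps.

Step 4
Reactants: 4 (2S,3R,5S)-2-methyl-5-(prop-1-en-2-yl)-2,3-bis(triethylsilyloxy)cyclohexan-1-one
Product: 7 (1S,3R,4S)-4-methyl-5-oxo-3,4-bis(triethylsilyloxy)cyclohexyl acetate, via methoxy hydroperoxide 5 (not isolated), via peroxyacetate 6 (not isolated)
Conditions: O3, CH2Cl2/MeOH (4:1), −78 °C; then Ac2O, Et3N, DMAP (cat.), 0 °C → rt
Reagents that add atoms: ozone, [O-][O+]=O; methanol, CO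
Why: ozonolysis in methanol followed by Criegee rearrangement of the peroxyacetate, the ring carbon migrating to oxygen with retention so that the isopropenyl C–C bond becomes a C–O bond (the acetyl carbons come from the isopropenyl group itself).

Step 5
Reactants: 7 (1S,3R,4S)-4-methyl-5-oxo-3,4-bis(triethylsilyloxy)cyclohexyl acetate
Product: 8 4-methyl-4,5-bis(triethylsilyloxy)cyclohexane-1,3-diol, the three stereocentres of 7 unchanged, both epimers at the new carbinol carbon next to the quaternary carbon
Conditions: iBu2AlH (5 equiv), CH2Cl2, −78 °C; aq. potassium sodium tartrate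
Reagents that add atoms: none
Why: hydride reduction of the ketone and reductive cleavage of the acetate in one operation under non-basic conditions, which avoids β-elimination of the β-acetoxy ketone; the new carbinol centre is erased in the next step.

Step 6
Reactants: 8 4-methyl-4,5-bis(triethylsilyloxy)cyclohexane-1,3-diol
Product: 9 (4S,5R)-4-methyl-4,5-bis(triethylsilyloxy)cyclohexane-1,3-dione
Conditions: Dess–Martin periodinane (3 equiv), NaHCO3, CH2Cl2, 0 °C → rt
Reagents that add atoms: none
Why: Dess–Martin oxidation of both secondary alcohols under buffered conditions, the β-hydroxy ketone stage being oxidised on to the 1,3-dione.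

Step 7
Reactants: 9 (4S,5R)-4-methyl-4,5-bis(triethylsilyloxy)cyclohexane-1,3-dione
Product: 10 (5R,6S)-2-chloro-3-hydroxy-6-methyl-5,6-bis(triethylsilyloxy)cyclohex-2-en-1-one (enol form of the 2-chloro-1,3-dione)
Conditions: N-chlorosuccinimide (1.0 equiv), CH2Cl2, 0 °C
Reagents that add atoms: N-chlorosuccinimide, O=C1CCC(=O)N1Cl
Why: electrophilic chlorination of the enolised 1,3-dione at the carbon between the two carbonyls (future C5), its only strongly nucleophilic position.

Step 8
Reactants: 10 (5R,6S)-2-chloro-3-hydroxy-6-methyl-5,6-bis(triethylsilyloxy)cyclohex-2-en-1-one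
Product: 11 (4S,5R)-2-chloro-4-methyl-3-oxo-4,5-bis(triethylsilyloxy)cyclohex-1-en-1-yl trifluoromethanesulfonate
Conditions: Tf2O (1.1 equiv), pyridine, CH2Cl2, −78 °C
Reagents that add atoms: trifluoromethanesulfonic anhydride, O=S(=O)(OS(=O)(=O)C(F)(F)F)C(F)(F)F
Why: O-sulfonylation of the vinylogous acid at the less hindered oxygen (next to the CH2, remote from the quaternary silyloxy carbon), which places the leaving group on the future C4a and keeps the carbonyl at C6.

Step 9
Reactants: 12 itaconic anhydride; 13 2-(trimethylsilyl)ethanol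
Product: 14 2-methylidene-4-oxo-4-[2-(trimethylsilyl)ethoxy]butanoic acid
Conditions: toluene, 60 °C
Reagents that add atoms: none
Why: alcoholysis of the cyclic anhydride at the non-conjugated, less hindered carbonyl, the general regiochemistry of itaconic anhydride, should give the 4-monoester.

Step 10
Reactants: 14 2-methylidene-4-oxo-4-[2-(trimethylsilyl)ethoxy]butanoic acid
Product: 15 (2S)-2-methyl-4-oxo-4-[2-(trimethylsilyl)ethoxy]butanoic acid
Conditions: H2 (5 bar), [Rh(cod)((R,R)-Et-DuPhos)]BF4 (0.5 mol %), MeOH, rt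
Reagents that add atoms: none
Why: rhodium–bisphospholane asymmetric hydrogenation of an itaconate half-ester, in which chelation by the ester carbonyl and the alkene fixes the enantioface; the (R,R) ligand is expected to deliver the (S) centre.

Step 11
Reactants: 15 (2S)-2-methyl-4-oxo-4-[2-(trimethylsilyl)ethoxy]butanoic acid
Product: 16 2-(trimethylsilyl)ethyl (3S)-4-hydroxy-3-methylbutanoate
Conditions: BH3·SMe2 (1.1 equiv), THF, −10 → 0 °C; MeOH
Reagents that add atoms: none
Why: chemoselective borane reduction of the free carboxylic acid through its acyloxyborane in the presence of the ester, the stereocentre being untouched; the hydroxy ester is used at once to avoid lactonisation.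

Step 12
Reactants: 16 2-(trimethylsilyl)ethyl (3S)-4-hydroxy-3-methylbutanoate
Product: 17 2-(trimethylsilyl)ethyl (3S)-3-methyl-4-oxobutanoate
Conditions: Dess–Martin periodinane, NaHCO3, CH2Cl2, 0 °C
Reagents that add atoms: none
Why: buffered Dess–Martin oxidation should give the α-branched aldehyde without epimerisation.

Step 13
Reactants: 17 2-(trimethylsilyl)ethyl (3S)-3-methyl-4-oxobutanoate; 18 2-(triphenylphosphoranylidene)propanal
Product: 19 2-(trimethylsilyl)ethyl (3S,4E)-3,5-dimethyl-6-oxohex-4-enoate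
Conditions: toluene, 80 °C
Reagents that add atoms: none
Why: Wittig olefination with the stabilised formyl ylide, which is (E)-selective for the trisubstituted enal and neutral enough to spare the α-stereocentre.

Step 14
Reactants: 19 2-(trimethylsilyl)ethyl (3S,4E)-3,5-dimethyl-6-oxohex-4-enoate
Product: 20 2-(trimethylsilyl)ethyl (3S,4E,6E)-7-iodo-3,5-dimethylhepta-4,6-dienoate
Conditions: CrCl2 (6 equiv), CHI3 (2 equiv), THF/dioxane (1:6), 0 °C → rt
Reagents that add atoms: iodoform, IC(I)I
Why: Takai olefination, the gem-dichromium reagent converting the enal into the (E)-vinyl iodide without touching the ester.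

Step 15
Reactants: 20 2-(trimethylsilyl)ethyl (3S,4E,6E)-7-iodo-3,5-dimethylhepta-4,6-dienoate
Product: 21 2-(trimethylsilyl)ethyl (3S,4E,6E)-3,5-dimethylnona-4,6-dien-8-ynoate
Conditions: HC≡CMgBr, ZnBr2, THF, 0 °C; then 20, Pd(PPh3)4 (5 mol %), THF, rt
Reagents that add atoms: ethynylmagnesium bromide, C#C[Mg]Br
Why: Negishi coupling of the alkenyl iodide with ethynylzinc bromide, which retains the (E)-geometry and gives the terminal enyne directly.

Step 16
Reactants: 11 (4S,5R)-2-chloro-4-methyl-3-oxo-4,5-bis(triethylsilyloxy)cyclohex-1-en-1-yl trifluoromethanesulfonate; 21 2-(trimethylsilyl)ethyl (3S,4E,6E)-3,5-dimethylnona-4,6-dien-8-ynoate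
Product: 22 2-(trimethylsilyl)ethyl (3S,4E,6E)-9-[(4S,5R)-2-chloro-4-methyl-3-oxo-4,5-bis(triethylsilyloxy)cyclohex-1-en-1-yl]-3,5-dimethylnona-4,6-dien-8-ynoate
Conditions: PdCl2(PPh3)2 (5 mol %), CuI (10 mol %), iPr2NEt, THF, rt
Reagents that add atoms: none
Why: Sonogashira coupling at the vinylogous acyl triflate, which undergoes oxidative addition far faster than the vinyl chloride.

Step 17
Reactants: 22 2-(trimethylsilyl)ethyl (3S,4E,6E)-9-[(4S,5R)-2-chloro-4-methyl-3-oxo-4,5-bis(triethylsilyloxy)cyclohex-1-en-1-yl]-3,5-dimethylnona-4,6-dien-8-ynoate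
Product: 24 2-(trimethylsilyl)ethyl (3S,4E,6E)-7-[(7S,8R)-5-chloro-7-methyl-6-oxo-7,8-bis(triethylsilyloxy)-7,8-dihydro-6H-isochromen-3-yl]-3,5-dimethylhepta-4,6-dienoate, via hydroxymethylene enynone 23 (not isolated)
Conditions: KN(SiMe3)2 (1.1 equiv), THF, −78 °C; HCO2CH2CF3 (2 equiv), −78 → 0 °C; then AcOH (1.2 equiv), AgOTf (10 mol %), 0 °C → rt, same flask
Reagents that add atoms: 2,2,2-trifluoroethyl formate, O=COCC(F)(F)F
Why: KN(SiMe3)2 can only remove a proton from C8a (C7 is quaternary, C5 carries chlorine), and the cross-conjugated dienolate is acylated by the formate in a vinylogous Claisen condensation: attack at C5 gives a non-enolisable chloro aldehyde that reverts by retro-Claisen, whereas the C8a adduct is drained as its stabilised hydroxymethylene enolate 23, which fixes the C1–C8a bond. After buffering with AcOH, the enol oxygen O2, held syn to the alkyne, adds anti across the silver-activated triple bond at C3, and protodemetalation at C4 gives the pyran with the C1=C8a, C3=C4 and C4a=C5 double bonds of the target. The closest known reaction types are the hydroxymethylenation of ketone enolates with 2,2,2-trifluoroethyl formate and the coinage-metal-catalysed cycloisomerisation of 2-alkynyl enols and o-alkynyl aryl aldehydes to pyrans. The pyran ring closes in the 6-endo-dig mode, favoured over 5-exo because C3 is the δ-terminus of the ynenone and is stabilised by the dienyl group. No stereocentre is created and C7 and C8 are spectators; loss of the C8 silyloxy group from the dienolate is held back by the low temperature and the poor leaving group. Chemoselectivity over the ester α-protons rests on the much higher acidity of the C8a–H bonds and on the use of about one equivalent of base.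

Step 18
Reactants: 24 2-(trimethylsilyl)ethyl (3S,4E,6E)-7-[(7S,8R)-5-chloro-7-methyl-6-oxo-7,8-bis(triethylsilyloxy)-7,8-dihydro-6H-isochromen-3-yl]-3,5-dimethylhepta-4,6-dienoate
Product: 25 (3S,4E,6E)-7-[(7S,8R)-5-chloro-7,8-dihydroxy-7-methyl-6-oxo-7,8-dihydro-6H-isochromen-3-yl]-3,5-dimethylhepta-4,6-dienoic acid
Conditions: tris(dimethylamino)sulfonium difluorotrimethylsilicate (6 equiv), DMF/H2O (20:1), 0 °C → rt; aq. NH4Cl
Reagents that add atoms: none
Why: fluoride-mediated desilylation of both triethylsilyl ethers together with β-elimination of the 2-(trimethylsilyl)ethyl ester in one operation, the water protonating the alkoxides so that the base-sensitive chromophore is not exposed to them.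

Compound list
1 | (S)-(+)-carvone | CC(=C)[C@@H]1CC(=O)C(C)=CC1 | starting material
2 | (1S,4S,6S)-1-methyl-4-(prop-1-en-2-yl)-7-oxabicyclo[4.1.0]heptan-2-one | CC(=C)[C@@H]1CC(=O)[C@@]2(C)O[C@H]2C1 | intermediate
3 | (2S,3R,5S)-2,3-dihydroxy-2-methyl-5-(prop-1-en-2-yl)cyclohexan-1-one | CC(=C)[C@@H]1CC(=O)[C@@](C)(O)[C@H](O)C1 | intermediate
4 | (2S,3R,5S)-2-methyl-5-(prop-1-en-2-yl)-2,3-bis(triethylsilyloxy)cyclohexan-1-one | CC(=C)[C@@H]1CC(=O)[C@@](C)(O[Si](CC)(CC)CC)[C@H](O[Si](CC)(CC)CC)C1 | intermediate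
5 | (2S,3R,5S)-5-(1-hydroperoxy-1-methoxyethyl)-2-methyl-2,3-bis(triethylsilyloxy)cyclohexan-1-one, both epimers at the side-chain carbon | COC(C)(OO)[C@@H]1CC(=O)[C@@](C)(O[Si](CC)(CC)CC)[C@H](O[Si](CC)(CC)CC)C1 | intermediate (not isolated)
6 | (2S,3R,5S)-5-[1-(acetylperoxy)-1-methoxyethyl]-2-methyl-2,3-bis(triethylsilyloxy)cyclohexan-1-one, both epimers at the side-chain carbon | COC(C)(OOC(C)=O)[C@@H]1CC(=O)[C@@](C)(O[Si](CC)(CC)CC)[C@H](O[Si](CC)(CC)CC)C1 | intermediate (not isolated)
7 | (1S,3R,4S)-4-methyl-5-oxo-3,4-bis(triethylsilyloxy)cyclohexyl acetate | CC(=O)O[C@@H]1CC(=O)[C@@](C)(O[Si](CC)(CC)CC)[C@H](O[Si](CC)(CC)CC)C1 | intermediate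
8 | 4-methyl-4,5-bis(triethylsilyloxy)cyclohexane-1,3-diol, stereocentres of 7 unchanged, both epimers at the new carbinol carbon | O[C@@H]1CC(O)[C@@](C)(O[Si](CC)(CC)CC)[C@H](O[Si](CC)(CC)CC)C1 | intermediate
9 | (4S,5R)-4-methyl-4,5-bis(triethylsilyloxy)cyclohexane-1,3-dione | O=C1CC(=O)[C@@](C)(O[Si](CC)(CC)CC)[C@H](O[Si](CC)(CC)CC)C1 | intermediate
10 | (5R,6S)-2-chloro-3-hydroxy-6-methyl-5,6-bis(triethylsilyloxy)cyclohex-2-en-1-one | OC1=C(Cl)C(=O)[C@@](C)(O[Si](CC)(CC)CC)[C@H](O[Si](CC)(CC)CC)C1 | intermediate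
11 | (4S,5R)-2-chloro-4-methyl-3-oxo-4,5-bis(triethylsilyloxy)cyclohex-1-en-1-yl trifluoromethanesulfonate | O=S(=O)(OC1=C(Cl)C(=O)[C@@](C)(O[Si](CC)(CC)CC)[C@H](O[Si](CC)(CC)CC)C1)C(F)(F)F | intermediate
12 | itaconic anhydride | C=C1CC(=O)OC1=O | starting material
13 | 2-(trimethylsilyl)ethanol | C[Si](C)(C)CCO | starting material
14 | 2-methylidene-4-oxo-4-[2-(trimethylsilyl)ethoxy]butanoic acid | C=C(CC(=O)OCC[Si](C)(C)C)C(=O)O | intermediate
15 | (2S)-2-methyl-4-oxo-4-[2-(trimethylsilyl)ethoxy]butanoic acid | OC(=O)[C@@H](C)CC(=O)OCC[Si](C)(C)C | intermediate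
16 | 2-(trimethylsilyl)ethyl (3S)-4-hydroxy-3-methylbutanoate | OC[C@@H](C)CC(=O)OCC[Si](C)(C)C | intermediate
17 | 2-(trimethylsilyl)ethyl (3S)-3-methyl-4-oxobutanoate | O=C[C@@H](C)CC(=O)OCC[Si](C)(C)C | intermediate
18 | 2-(triphenylphosphoranylidene)propanal | CC(C=O)=P(c1ccccc1)(c1ccccc1)c1ccccc1 | starting material
19 | 2-(trimethylsilyl)ethyl (3S,4E)-3,5-dimethyl-6-oxohex-4-enoate | O=C/C(C)=C/[C@@H](C)CC(=O)OCC[Si](C)(C)C | intermediate
20 | 2-(trimethylsilyl)ethyl (3S,4E,6E)-7-iodo-3,5-dimethylhepta-4,6-dienoate | I/C=C/C(C)=C/[C@@H](C)CC(=O)OCC[Si](C)(C)C | intermediate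
21 | 2-(trimethylsilyl)ethyl (3S,4E,6E)-3,5-dimethylnona-4,6-dien-8-ynoate | C#C/C=C/C(C)=C/[C@@H](C)CC(=O)OCC[Si](C)(C)C | intermediate
22 | 2-(trimethylsilyl)ethyl (3S,4E,6E)-9-[(4S,5R)-2-chloro-4-methyl-3-oxo-4,5-bis(triethylsilyloxy)cyclohex-1-en-1-yl]-3,5-dimethylnona-4,6-dien-8-ynoate | CC(/C=C/C#CC1=C(Cl)C(=O)[C@@](C)(O[Si](CC)(CC)CC)[C@H](O[Si](CC)(CC)CC)C1)=C\[C@@H](C)CC(=O)OCC[Si](C)(C)C | intermediate
23 | 2-(trimethylsilyl)ethyl (3S,4E,6E)-9-[(4S,5R,6E)-2-chloro-6-(hydroxymethylidene)-4-methyl-3-oxo-4,5-bis(triethylsilyloxy)cyclohex-1-en-1-yl]-3,5-dimethylnona-4,6-dien-8-ynoate | CC(/C=C/C#CC1=C(Cl)C(=O)[C@@](C)(O[Si](CC)(CC)CC)[C@H](O[Si](CC)(CC)CC)/C1=C/O)=C\[C@@H](C)CC(=O)OCC[Si](C)(C)C | intermediate (not isolated)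
24 | 2-(trimethylsilyl)ethyl (3S,4E,6E)-7-[(7S,8R)-5-chloro-7-methyl-6-oxo-7,8-bis(triethylsilyloxy)-7,8-dihydro-6H-isochromen-3-yl]-3,5-dimethylhepta-4,6-dienoate | CC(/C=C/C1=CC2=C(Cl)C(=O)[C@@](C)(O[Si](CC)(CC)CC)[C@H](O[Si](CC)(CC)CC)C2=CO1)=C\[C@@H](C)CC(=O)OCC[Si](C)(C)C | intermediate
25 | (3S,4E,6E)-7-[(7S,8R)-5-chloro-7,8-dihydroxy-7-methyl-6-oxo-7,8-dihydro-6H-isochromen-3-yl]-3,5-dimethylhepta-4,6-dienoic acid | CC(/C=C/C1=CC2=C(Cl)C(=O)[C@@](C)(O)[C@H](O)C2=CO1)=C\[C@@H](C)CC(=O)O | target

Total step count: 18. Longest linear sequence: 11 steps (steps 1–8 and 16–18, from (S)-carvone); the side-chain branch (steps 9–15) joins at step 16.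

Steps most likely to fail

1. Step 17. The formylation may go astray (reaction at the ester enolate, or β-elimination of the C8 silyloxy group from the dienolate), or the sequence may stall at the open hydroxymethylene stage. Fallback, setting out from 22 and returning at 24: soft enolisation of 22 (Et3SiOTf, Et3N, CH2Cl2, −78 °C) should give the triethylsilyl dienol ether F1 without strong base. F1 is treated with (chloromethylene)dimethylammonium chloride in CH2Cl2 at −40 → 0 °C; vinylogous Mukaiyama-type attack through C8a with loss of the enol silyl group should give the dimethylaminomethylidene enone F2. Aqueous NaOAc added to the same flask hydrolyses the enaminone to 23, and AgOTf then closes the pyran to 24, so both bonds are still made in one flask.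

2. Step 18. Base-induced degradation of the liberated diol chromophore (retro-aldol or ketol shift, nucleophile addition at C1) may compete, or ester cleavage may be incomplete. Fallback, setting out from 21 and returning at 25: the ester is unmasked before the chromophore exists, so that the last step needs only acidic fluoride. Bu4NF in THF converts 21 into the dienyne acid F3. Sonogashira coupling of F3 with 11 (PdCl2(PPh3)2, CuI, excess iPr2NEt) gives the enynone acid F4. The formylation–cyclisation of step 17, run with one further equivalent of KN(SiMe3)2 so that the carboxylate is a spectator, gives through the hydroxymethylene acid F5 the bis-silylated acid F6. HF·pyridine buffered with pyridine in THF at 0 °C then removes the two triethylsilyl ethers to give 25.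

3. Step 4. β-Elimination of acetate from the β-acetoxy ketone under the amine conditions, or incomplete rearrangement of the peroxyacetate, may lower the throughput. Fallback, setting out from 4 and returning at 9: ozonolysis of 4 in MeOH at −78 °C is followed by FeSO4·7H2O and TEMPO (0 °C → rt). Reductive O–O cleavage, β-scission and radical trapping should give the alkoxyamine F7 in place of the acetate. Oxidation of F7 with mCPBA (CH2Cl2, 0 °C) converts the N–O–CH unit into the ketone and gives dione 9 directly, bypassing 7 and 8.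

Further compounds
F1 | step 17 | triethylsilyl dienol ether of 22: 2-(trimethylsilyl)ethyl (3S,4E,6E)-9-[(3R,4S)-6-chloro-4-methyl-3,4,5-tris(triethylsilyloxy)cyclohexa-1,5-dien-1-yl]-3,5-dimethylnona-4,6-dien-8-ynoate | CC(/C=C/C#CC1=C[C@@H](O[Si](CC)(CC)CC)[C@](C)(O[Si](CC)(CC)CC)C(O[Si](CC)(CC)CC)=C1Cl)=C\[C@@H](C)CC(=O)OCC[Si](C)(C)C
F2 | step 17 | dimethylaminomethylidene enone: analogue of 23 with NMe2 in place of OH on the exocyclic methylidene carbon, either geometry | CC(/C=C/C#CC1=C(Cl)C(=O)[C@@](C)(O[Si](CC)(CC)CC)[C@H](O[Si](CC)(CC)CC)C1=CN(C)C)=C\[C@@H](C)CC(=O)OCC[Si](C)(C)C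
F3 | step 18 | (3S,4E,6E)-3,5-dimethylnona-4,6-dien-8-ynoic acid | C#C/C=C/C(C)=C/[C@@H](C)CC(=O)O
F4 | step 18 | enynone acid: free carboxylic acid corresponding to 22 | CC(/C=C/C#CC1=C(Cl)C(=O)[C@@](C)(O[Si](CC)(CC)CC)[C@H](O[Si](CC)(CC)CC)C1)=C\[C@@H](C)CC(=O)O
F5 | step 18 | hydroxymethylene acid: free carboxylic acid corresponding to 23 (not isolated) | CC(/C=C/C#CC1=C(Cl)C(=O)[C@@](C)(O[Si](CC)(CC)CC)[C@H](O[Si](CC)(CC)CC)/C1=C/O)=C\[C@@H](C)CC(=O)O
F6 | step 18 | bis-silylated acid: free carboxylic acid corresponding to 24 | CC(/C=C/C1=CC2=C(Cl)C(=O)[C@@](C)(O[Si](CC)(CC)CC)[C@H](O[Si](CC)(CC)CC)C2=CO1)=C\[C@@H](C)CC(=O)O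
F7 | step 4 | alkoxyamine: (2S,3R)-2-methyl-5-[(2,2,6,6-tetramethylpiperidin-1-yl)oxy]-2,3-bis(triethylsilyloxy)cyclohexan-1-one, both epimers at the aminoxy carbon | CC1(C)CCCC(C)(C)N1OC1CC(=O)[C@@](C)(O[Si](CC)(CC)CC)[C@H](O[Si](CC)(CC)CC)C1
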